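**Retrosynthetic overview**
- The target comes from a bicyclic exocyclic alkene by Markovnikov hydration of C8=C12, so the C8 carbinol is made last (drimane numbering, see remark).
- The bicyclic alkene comes from an acyclic epoxy diene by one radical bicyclisation started by trivalent titanium: ring A closes first (bond C4–C5), then ring B (bond C9–C10). C4, C5, C9 and C10 are set in this step, relative to C3.
- Enabling feature: the trans-decalin is a folded farnesyl chain. In ring A, C3(OH)–C4(quaternary) is an opened oxirane; the ring-fusion pair C5(H)/C10(CH3) and the ring B pair C9(H, CH2OAr)/C8(CH3) are two former trisubstituted E alkenes, so the radical site can pass C4 → C10 → C8.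
- The epoxy diene comes from angeloylation of an epoxy alcohol, made by asymmetric epoxidation of the E allylic alcohol obtained by allylic oxidation of umbelliprenin (umbelliferone + farnesyl bromide). No protecting groups are used.

Key step: step 5

Remark (assumption on the chemistry): the acyl group is angeloyl, (Z)-2-methylbut-2-enoyl, as drawn; positions are numbered as in drimanes (C3 ring A carbinol, C4 quaternary carbon with CH3 and CH2O-angeloyl, C5 ring-fusion CH, C10 ring-fusion carbon with CH3, C9 CH with CH2OAr, C8 tertiary carbinol, C12 its methyl; Ar = 2-oxo-2H-chromen-7-yl); compounds 1, 2 and 6 are taken as commercial.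

**Step 1**
Reactants: 1 umbelliferone (7-hydroxy-2H-chromen-2-one); 2 (2E,6E)-farnesyl bromide
Product: 3 umbelliprenin (7-[(2E,6E)-3,7,11-trimethyldodeca-2,6,10-trienyloxy]-2H-chromen-2-one)
Conditions: K2CO3, acetone, reflux
Reagents that add atoms: none
Why: Williamson ether synthesis; the phenoxide of 1 should displace the primary allylic bromide by SN2 at oxygen, with no new stereocenter and both E alkenes untouched.

**Step 2**
Reactants: 3 umbelliprenin
Product: 4 (10E)-12-hydroxyumbelliprenin (7-[(2E,6E,10E)-12-hydroxy-3,7,11-trimethyldodeca-2,6,10-trienyloxy]-2H-chromen-2-one)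
Conditions: SeO2 (0.3 equiv), t-BuOOH (3 equiv), salicylic acid (0.1 equiv), CH2Cl2, 0 °C to rt, stopped at partial conversion, 3 recycled
Reagents that add atoms: selenium dioxide, O=[Se]=O (oxygen donor, catalytic); tert-butyl hydroperoxide, CC(C)(C)OO (terminal oxidant that restores SeO2)
Why: Riley allylic oxidation (ene reaction, then 2,3-sigmatropic shift) should go at the terminal isopropylidene, the most electron-rich and least hindered alkene, and only at its E methyl group, which fixes the E geometry of the new allylic alcohol; the alkene next to the aryloxy group is deactivated.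

**Step 3**
Reactants: 4 (10E)-12-hydroxyumbelliprenin
Product: 5 epoxy alcohol 7-{(2E,6E)-9-[(2R,3R)-3-(hydroxymethyl)-3-methyloxiran-2-yl]-3,7-dimethylnona-2,6-dienyloxy}-2H-chromen-2-one
Conditions: Ti(OiPr)4 (0.1 equiv), D-(−)-diethyl tartrate (0.12 equiv), t-BuOOH (2 equiv, in decane), 4 Å molecular sieves, CH2Cl2, −20 °C
Reagents that add atoms: tert-butyl hydroperoxide, CC(C)(C)OO
Why: Katsuki–Sharpless asymmetric epoxidation; only the alkene of the allylic alcohol is bound and oxidised at titanium, and D-(−)-tartrate on an (E)-2-methylalk-2-en-1-ol should give the (2R,3R)-oxirane, which fixes the later C3 carbinol and through it the absolute configuration of the decalin.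

**Step 4**
Reactants: 5 epoxy alcohol; 6 angelic acid ((Z)-2-methylbut-2-enoic acid)
Product: 8 epoxy angelate {(2R,3R)-2-methyl-3-[(3E,7E)-3,7-dimethyl-9-(2-oxo-2H-chromen-7-yloxy)nona-3,7-dienyl]oxiran-2-yl}methyl (Z)-2-methylbut-2-enoate, via angelic 2,4,6-trichlorobenzoic anhydride 7 (not isolated)
Conditions: 6, 2,4,6-trichlorobenzoyl chloride, Et3N, toluene, rt; filter; then 5, 60–70 °C (no DMAP)
Reagents that add atoms: none
Why: Yamaguchi-type mixed-anhydride esterification run without a nucleophilic catalyst should acylate the unhindered primary alcohol without Z to E isomerisation of the angeloyl unit; the oxirane and its two stereocenters are not touched.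

**Step 5**
Reactants: 8 epoxy angelate
Product: 10 bicyclic hydroxy alkene [(1S,2R,4aR,5R,8aS)-2-hydroxy-1,4a-dimethyl-6-methylidene-5-{[(2-oxo-2H-chromen-7-yl)oxy]methyl}decahydronaphthalen-1-yl]methyl (Z)-2-methylbut-2-enoate, via trimethylsilyl ether 9 (not isolated)
Conditions: Cp2TiCl2 (0.2 equiv), Mn dust, TMSCl, 2,4,6-collidine, degassed THF, rt, slow addition of 8; then 1 M HCl, THF
Reagents that add atoms: none
Why: Cp2TiCl (trivalent titanium, made from Cp2TiCl2 and Mn) should open the oxirane by single-electron transfer at its more substituted carbon to give the tertiary beta-titanoxy radical at C4, which adds to C5 of the central E alkene; the tertiary C10 radical then adds to C9 of the allylic-ether alkene, and the tertiary C8 radical is trapped by a second Cp2TiCl and loses hydride from its methyl group to leave the exocyclic alkene, the closest known reaction type being the Cp2TiCl-catalysed radical bicyclisation of 10,11-epoxyfarnesyl acetate to 3-hydroxyalbicanyl acetate. Ring A closes 6-endo-trig (bond C4–C5) and ring B closes 6-endo-trig (bond C9–C10), each preferred over 5-exo because the methyl group on the inner alkene carbon blocks the exo position and the endo mode gives a tertiary radical. C3 is carried unchanged from the oxirane; C5 and C10 should come out trans because the E central alkene reacts through a chair–chair transition state with the C3–O–Ti group equatorial; C9 should carry CH2OAr equatorial (C9–H anti to the C10 methyl) because of the E geometry of the terminating alkene in the second chair. C4 is the one center not fixed by stereospecificity, since the radical is planar: it should be set by the rotamer that keeps the larger CH2O-angeloyl group eclipsing C3–H, the future equatorial position away from the C10 methyl, so that it ends trans to the angular methyl as in the target. The step needs chemoselectivity for the epoxide over the angelate and coumarin acceptors and ring closure faster than titanium trapping of the C4 radical (which would expel angelate); the poor radical-acceptor quality of the trisubstituted conjugated ester and of the lactone, and the low standing concentration of Cp2TiCl kept by slow addition and TMSCl/collidine turnover, should secure this.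

**Step 6**
Reactants: 10 bicyclic hydroxy alkene
Product: 12 target [(1S,2R,4aR,5R,6S,8aS)-2,6-dihydroxy-1,4a,6-trimethyl-5-{[(2-oxo-2H-chromen-7-yl)oxy]methyl}decahydronaphthalen-1-yl]methyl (Z)-2-methylbut-2-enoate, via tertiary hydroperoxide 11 (not isolated)
Conditions: Co(acac)2 (0.2 equiv), PhSiH3, O2 (1 atm), THF, 0 °C to rt; then PPh3, 0 °C
Reagents that add atoms: dioxygen, O=O
Why: Mukaiyama hydration by hydrogen-atom transfer from a cobalt hydride; the 1,1-disubstituted alkene should react well ahead of the trisubstituted conjugated angelate and the coumarin alkene, hydrogen goes to the CH2 terminus to give the tertiary C8 radical, and O2 should be taken up on the face opposite the syn-axial C10 methyl (equatorial C–O bond), placing the C8 hydroxyl trans to the angular methyl; PPh3 reduces the hydroperoxide.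

**Compound list**
1 | umbelliferone (7-hydroxy-2H-chromen-2-one) | Oc1ccc2ccc(=O)oc2c1 | starting material
2 | (2E,6E)-farnesyl bromide | CC(C)=CCC/C(C)=C/CC/C(C)=C/CBr | starting material
3 | umbelliprenin | CC(C)=CCC/C(C)=C/CC/C(C)=C/COc1ccc2ccc(=O)oc2c1 | intermediate
4 | (10E)-12-hydroxyumbelliprenin | OC/C(C)=C/CC/C(C)=C/CC/C(C)=C/COc1ccc2ccc(=O)oc2c1 | intermediate
5 | (2R,3R)-epoxy alcohol | OC[C@@]1(C)O[C@@H]1CC/C(C)=C/CC/C(C)=C/COc1ccc2ccc(=O)oc2c1 | intermediate
6 | angelic acid | C/C=C(/C)C(=O)O | starting material
7 | angelic 2,4,6-trichlorobenzoic anhydride | C/C=C(/C)C(=O)OC(=O)c1c(Cl)cc(Cl)cc1Cl | intermediate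
8 | (2R,3R)-epoxy angelate | C/C=C(/C)C(=O)OC[C@@]1(C)O[C@@H]1CC/C(C)=C/CC/C(C)=C/COc1ccc2ccc(=O)oc2c1 | intermediate
9 | C3 trimethylsilyl ether of 10 | C/C=C(/C)C(=O)OC[C@]1(C)[C@H]2CCC(=C)[C@@H](COc3ccc4ccc(=O)oc4c3)[C@]2(C)CC[C@H]1O[Si](C)(C)C | intermediate
10 | bicyclic hydroxy alkene (C8=C12 exocyclic) | C/C=C(/C)C(=O)OC[C@]1(C)[C@H]2CCC(=C)[C@@H](COc3ccc4ccc(=O)oc4c3)[C@]2(C)CC[C@H]1O | intermediate
11 | C8 tertiary hydroperoxide | C/C=C(/C)C(=O)OC[C@]1(C)[C@H]2CC[C@](C)(OO)[C@@H](COc3ccc4ccc(=O)oc4c3)[C@]2(C)CC[C@H]1O | intermediate
12 | CNP0139045.1 | C/C=C(/C)C(=O)OC[C@]1(C)[C@H]2CC[C@](C)(O)[C@@H](COc3ccc4ccc(=O)oc4c3)[C@]2(C)CC[C@H]1O | target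

**Total step count:** 6
**Longest linear sequence:** 6 steps (from 1 and 2 to 12)

**Steps most likely to fail**

Step 5. Rotation about C3–C4 in the planar C4 radical may erode the configuration at C4, and trapping of that radical by titanium before ring closure may expel angelate. The fallback sets out from 5 and comes back at 10. Compound 5 is silylated (TBDPSCl, imidazole, DMF) to the tert-butyldiphenylsilyl ether F1. A cationic epoxide-initiated polyene cyclisation (MeAlCl2, CH2Cl2, −78 °C) then closes both rings with inversion at the oxirane carbon, so C4 follows stereospecifically from the E geometry made in step 2. Proton loss from the methyl group of the C8 cation should give the silyl-protected hydroxy alkene F2; control of this proton loss is the known weakness of the alternative. TBAF in THF frees the diol F3, whose primary hydroxyl is acylated in preference to the hindered secondary one with mixed anhydride 7 (toluene, 60 °C) to give 10.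

Step 6. Oxygen capture at the C8 radical may show poor facial selectivity, and hydrogen-atom transfer to the conjugated angelate may compete. The fallback sets out from 10 and comes back at 12. Epoxidation with mCPBA, NaHCO3, CH2Cl2, 0 °C should attack only the exocyclic alkene, from the face opposite the C10 methyl, to give the spiro epoxide F4. LiI, AcOH, THF opens it at the CH2 carbon to the iodohydrin F5. Bu3SnH, Et3B, air, toluene, 0 °C removes iodine and gives 12.

Step 2. Oxidation may spread over the three trisubstituted alkenes and run on to the aldehyde. The fallback sets out from 3 and comes back at 4. Terminal-selective bromohydrin formation (NBS, THF/H2O, 0 °C) gives the bromohydrin F6. K2CO3, MeOH closes it to the racemic terminal epoxide F7. HIO4·2H2O in THF/Et2O cleaves the epoxide to the aldehyde F8. Wittig reaction with Ph3P=C(CH3)CHO (toluene, 80 °C) gives the E enal F9, and Luche reduction (NaBH4, CeCl3·7H2O, MeOH, −40 °C) gives 4.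

**Further compounds**
F1 | step 5 | tert-butyldiphenylsilyl ether of 5 | CC(C)(C)[Si](OC[C@@]1(C)O[C@@H]1CC/C(C)=C/CC/C(C)=C/COc1ccc2ccc(=O)oc2c1)(c1ccccc1)c1ccccc1
F2 | step 5 | silyl-protected bicyclic hydroxy alkene | CC(C)(C)[Si](OC[C@]1(C)[C@H]2CCC(=C)[C@@H](COc3ccc4ccc(=O)oc4c3)[C@]2(C)CC[C@H]1O)(c1ccccc1)c1ccccc1
F3 | step 5 | bicyclic diol (C3 and CH2 hydroxyls free) | OC[C@]1(C)[C@H]2CCC(=C)[C@@H](COc3ccc4ccc(=O)oc4c3)[C@]2(C)CC[C@H]1O
F4 | step 6 | C8 spiro epoxide of 10 | C/C=C(/C)C(=O)OC[C@]1(C)[C@H]2CC[C@@]3(CO3)[C@@H](COc4ccc5ccc(=O)oc5c4)[C@]2(C)CC[C@H]1O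
F5 | step 6 | C8 hydroxy C12 iodide (iodohydrin) | C/C=C(/C)C(=O)OC[C@]1(C)[C@H]2CC[C@](CI)(O)[C@@H](COc3ccc4ccc(=O)oc4c3)[C@]2(C)CC[C@H]1O
F6 | step 2 | 10-bromo-11-hydroxy-10,11-dihydroumbelliprenin (racemic) | CC(C)(O)C(Br)CC/C(C)=C/CC/C(C)=C/COc1ccc2ccc(=O)oc2c1
F7 | step 2 | 10,11-epoxyumbelliprenin (racemic) | CC1(C)OC1CC/C(C)=C/CC/C(C)=C/COc1ccc2ccc(=O)oc2c1
F8 | step 2 | (4E,8E)-4,8-dimethyl-10-(2-oxo-2H-chromen-7-yloxy)deca-4,8-dienal | O=CCC/C(C)=C/CC/C(C)=C/COc1ccc2ccc(=O)oc2c1
F9 | step 2 | (2E,6E,10E)-2,6,10-trimethyl-12-(2-oxo-2H-chromen-7-yloxy)dodeca-2,6,10-trienal | O=C/C(C)=C/CC/C(C)=C/CC/C(C)=C/COc1ccc2ccc(=O)oc2c1
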